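**Retrosynthetic overview**

- The ester is made last from the C4 alkoxide and salicylic acid acetonide; the C3 carbinol comes from i-PrMgCl/CeCl3 addition to a C3 ketone, and the C6 methyl group from an enol triflate.
- Enabling feature: in the seven-membered ring (C3a, C4, C5, C6, C7, C8, C8a) the oxygen-bearing C4 and the methyl-bearing alkene carbon C6 stand 1,3 across the C5 methylene, and the C6=C7 alkene runs on to C8 and the quaternary C8a. This is the pattern of a ring-fused 3-siloxycyclohept-3-en-1-one (ketone at C4, silyl enol ether at C6=C7).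
- Key disconnection: C5–C6 and C8–C8a, a Brook rearrangement-mediated (3+4) annulation of the lithium enolate of a 1-acetyl-2-methylcyclopentene (C8a, C3a, C4, C5) with acryloyl(tert-butyl)dimethylsilane (C6, C7, C8).
- Ring order: the cyclopentene is bought and made chiral by CBS reduction; a cyclopropane forms and opens as a temporary ring inside the key step; the seven-membered ring is closed last. The C3 silyloxy stereocenter relays chirality to C8a, C3a and C4 and is then replaced by the tertiary carbinol.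

Key step: step 5

Remark on locants: the azulene locants of the target are kept for all bicyclic compounds; TBS = tert-butyldimethylsilyl, TIPS = triisopropylsilyl.
Assumption: in the CBS reduction the bromoalkenyl carbon acts as the large group, so the (R)-oxazaborolidine gives the (S)-alcohol; compounds 1, 6 and 23 are taken as commercial.

**Step 1**
Reactants: 1 2-bromo-3-methylcyclopent-2-en-1-one
Product: 2 (1S)-2-bromo-3-methylcyclopent-2-en-1-ol
Conditions: (R)-2-methyl-CBS-oxazaborolidine (10 mol %), BH3·SMe2, THF, −10 °C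
Reagents that add atoms: none
Why: Corey–Bakshi–Shibata reduction: the ketone binds the oxazaborolidine with the bromoalkenyl carbon as the large group, so hydride reaches one carbonyl face and sets the carbinol center (the later C3) as S.

**Step 2**
Reactants: 2 (1S)-2-bromo-3-methylcyclopent-2-en-1-ol
Product: 3 {[(1S)-2-bromo-3-methylcyclopent-2-en-1-yl]oxy}(tert-butyl)dimethylsilane
Conditions: TBSCl, imidazole, DMF, rt
Reagents that add atoms: tert-butyldimethylsilyl chloride, CC(C)(C)[Si](C)(C)Cl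
Why: Imidazole-promoted silylation of a secondary alcohol; the bulky silyl ether is the control element for the key step and the stereocenter is not touched.

**Step 3**
Reactants: 3 {[(1S)-2-bromo-3-methylcyclopent-2-en-1-yl]oxy}(tert-butyl)dimethylsilane
Product: 5 1-[(5S)-5-{[tert-butyl(dimethyl)silyl]oxy}-2-methylcyclopent-1-en-1-yl]ethan-1-one, via vinyllithium 4 (not isolated)
Conditions: t-BuLi (2.1 equiv), Et2O, −78 °C; then MeC(O)N(OMe)Me, −78 → 0 °C
Reagents that add atoms: N-methoxy-N-methylacetamide, CC(=O)N(C)OC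
Why: Bromine–lithium exchange followed by Weinreb ketone synthesis: the chelated tetrahedral adduct stops over-addition, and at −78 °C the vinyllithium is acylated faster than the silyl group can migrate from oxygen to carbon.

**Step 4**
Reactants: 6 methoxyallene (1-methoxypropa-1,2-diene)
Product: 9 1-[tert-butyl(dimethyl)silyl]prop-2-en-1-one, via lithioallene 7 (not isolated), via silylallene 8 (not isolated)
Conditions: n-BuLi, THF, −78 °C; TBSCl, −78 → 0 °C; then 1 M aq. HCl, THF, 0 °C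
Reagents that add atoms: tert-butyldimethylsilyl chloride, CC(C)(C)[Si](C)(C)Cl; water, O
Why: α-Lithiation and silylation of methoxyallene followed by acid hydrolysis of the allenyl enol ether, the standard entry to α,β-unsaturated acylsilanes; no stereocenter is formed.

**Step 5**
Reactants: 5 1-[(5S)-5-{[tert-butyl(dimethyl)silyl]oxy}-2-methylcyclopent-1-en-1-yl]ethan-1-one; 9 1-[tert-butyl(dimethyl)silyl]prop-2-en-1-one
Product: 13 (3S,3aR,8aR)-3,6-bis{[tert-butyl(dimethyl)silyl]oxy}-8a-methyl-2,3,3a,5,8,8a-hexahydroazulen-4(1H)-one, via lithium dienolate 10 (not isolated), via cyclopropanolate 11 (not isolated), via bicyclic enolate 12 (not isolated)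
Conditions: LiN(i-Pr)2 (1.05 equiv), THF, −78 °C; add 9, −78 → 0 °C; then AcOH, −78 °C
Reagents that add atoms: none
Why: Brook rearrangement-mediated (3+4) annulation: the methylene carbon of dienolate 10 adds to the acylsilane carbonyl of 9, the silyl group shifts from carbon to oxygen (1,2-Brook rearrangement) and the siloxyallyl carbanion adds to the ketone carbonyl to give the cis-1,2-divinylcyclopropanolate 11, whose oxyanion-accelerated Cope rearrangement gives the ring-fused enolate 12, which AcOH protonates at C3a. The closest known reaction type is the annulation of acryloylsilanes with lithium enolates of 1-acetylcycloalkenes to ring-fused 3-siloxycyclohept-3-en-1-ones. The temporary cyclopropane closes by intramolecular carbonyl addition (3-exo-trig), and the seven-membered ring closes in the 3,3-sigmatropic shift through a boat transition state that joins C8 to C8a while the cyclopropane bond opens. C8a is set because the carbanion, and after it the vinyl terminus, must come to the cyclopentene face opposite to the OTBS group at C3; C3a is set by protonation of 12 on that same face, away from OTBS and the 8a-methyl group, which gives the trans ring fusion. The step needs 1,2- over 1,4-addition to 9 (secured by the hard lithium enolate at −78 °C and the very electrophilic acylsilane carbonyl), a cis-divinyl arrangement (secured by the coupled Brook shift and ring closure) and a regiodefined product (the ketone at C4 and the silyl enol ether at C6=C7 follow from the mechanism).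

**Step 6**
Reactants: 13 (3S,3aR,8aR)-3,6-bis{[tert-butyl(dimethyl)silyl]oxy}-8a-methyl-2,3,3a,5,8,8a-hexahydroazulen-4(1H)-one
Product: 14 (3S,3aS,4S,8aR)-3,6-bis{[tert-butyl(dimethyl)silyl]oxy}-8a-methyl-1,2,3,3a,4,5,8,8a-octahydroazulen-4-ol
Conditions: SmI2 (2.5 equiv), H2O, Et3N, THF, 0 °C
Reagents that add atoms: none
Why: Single-electron (ketyl) reduction with SmI2/H2O/amine: the samarium-bound oxygen takes the equatorial position away from the axial 8a-methyl group and carbon is protonated from the axial side, so C4 should carry the equatorial OH trans to the 8a-methyl group and cis to H-3a, as in the target, while the fast, nearly neutral conditions spare the silyl enol ether and the epimerizable C3a center.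

**Step 7**
Reactants: 14 (3S,3aS,4S,8aR)-3,6-bis{[tert-butyl(dimethyl)silyl]oxy}-8a-methyl-1,2,3,3a,4,5,8,8a-octahydroazulen-4-ol
Product: 15 (3S,3aR,4S,8aR)-3,6-bis{[tert-butyl(dimethyl)silyl]oxy}-8a-methyl-4-{[tri(propan-2-yl)silyl]oxy}-1,2,3,3a,4,5,8,8a-octahydroazulene
Conditions: TIPSOTf, 2,6-lutidine, CH2Cl2, −78 → 0 °C
Reagents that add atoms: triisopropylsilyl trifluoromethanesulfonate, CC(C)[Si](C(C)C)(C(C)C)OS(=O)(=O)C(F)(F)F
Why: Silylation with a silyl triflate and a hindered pyridine base, which protects the hindered C4 alcohol without forming an alkoxide that could take over the enol silyl group.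

**Step 8**
Reactants: 15 (3S,3aR,4S,8aR)-3,6-bis{[tert-butyl(dimethyl)silyl]oxy}-8a-methyl-4-{[tri(propan-2-yl)silyl]oxy}-1,2,3,3a,4,5,8,8a-octahydroazulene
Product: 17 (3S,3aR,4S,8aR)-3-{[tert-butyl(dimethyl)silyl]oxy}-8a-methyl-4-{[tri(propan-2-yl)silyl]oxy}-1,2,3,3a,4,5,8,8a-octahydroazulen-6-yl trifluoromethanesulfonate, via cesium enolate 16 (not isolated)
Conditions: CsF, PhNTf2, DME, rt
Reagents that add atoms: N-phenylbis(trifluoromethanesulfonimide), O=S(=O)(N(c1ccccc1)S(=O)(=O)C(F)(F)F)C(F)(F)F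
Why: Fluoride-induced unmasking of the silyl enol ether with in situ triflation of the enolate (enol triflate formation), which keeps the C6=C7 position fixed by the annulation; the alkyl silyl ethers react much more slowly with CsF in DME.

**Step 9**
Reactants: 17 (3S,3aR,4S,8aR)-3-{[tert-butyl(dimethyl)silyl]oxy}-8a-methyl-4-{[tri(propan-2-yl)silyl]oxy}-1,2,3,3a,4,5,8,8a-octahydroazulen-6-yl trifluoromethanesulfonate
Product: 18 (3S,3aR,4S,8aR)-3-{[tert-butyl(dimethyl)silyl]oxy}-6,8a-dimethyl-4-{[tri(propan-2-yl)silyl]oxy}-1,2,3,3a,4,5,8,8a-octahydroazulene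
Conditions: MeMgBr, Fe(acac)3 (5 mol %), THF/NMP, −30 → 0 °C
Reagents that add atoms: methylmagnesium bromide, C[Mg]Br
Why: Iron-catalyzed Kumada-type cross-coupling of an alkenyl triflate with a methyl Grignard reagent, which replaces OTf by CH3 without moving the C6=C7 double bond and tolerates silyl ethers.

**Step 10**
Reactants: 18 (3S,3aR,4S,8aR)-3-{[tert-butyl(dimethyl)silyl]oxy}-6,8a-dimethyl-4-{[tri(propan-2-yl)silyl]oxy}-1,2,3,3a,4,5,8,8a-octahydroazulene
Product: 19 (3S,3aR,4S,8aR)-6,8a-dimethyl-4-{[tri(propan-2-yl)silyl]oxy}-1,2,3,3a,4,5,8,8a-octahydroazulen-3-ol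
Conditions: HF·pyridine, pyridine, THF, 0 °C → rt
Reagents that add atoms: none
Why: Selective desilylation: a secondary TBS ether is cleaved by buffered HF·pyridine much faster than the more hindered secondary TIPS ether, which frees only the C3 alcohol.

**Step 11**
Reactants: 19 (3S,3aR,4S,8aR)-6,8a-dimethyl-4-{[tri(propan-2-yl)silyl]oxy}-1,2,3,3a,4,5,8,8a-octahydroazulen-3-ol
Product: 20 (3aS,4S,8aR)-6,8a-dimethyl-4-{[tri(propan-2-yl)silyl]oxy}-2,3a,4,5,8,8a-hexahydroazulen-3(1H)-one
Conditions: Dess–Martin periodinane, CH2Cl2, rt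
Reagents that add atoms: none
Why: Dess–Martin oxidation of the secondary alcohol under mild, non-basic conditions, so that the C3a center next to the new ketone keeps its configuration.

**Step 12**
Reactants: 20 (3aS,4S,8aR)-6,8a-dimethyl-4-{[tri(propan-2-yl)silyl]oxy}-2,3a,4,5,8,8a-hexahydroazulen-3(1H)-one
Product: 21 (3R,3aS,4S,8aR)-6,8a-dimethyl-3-(propan-2-yl)-4-{[tri(propan-2-yl)silyl]oxy}-1,2,3,3a,4,5,8,8a-octahydroazulen-3-ol
Conditions: CeCl3 (anhydrous, 1.5 equiv), i-PrMgCl (1.5 equiv), THF, −78 → 0 °C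
Reagents that add atoms: isopropylmagnesium chloride, CC(C)[Mg]Cl
Why: Organocerium (Imamoto) 1,2-addition, which suppresses enolization and β-hydride reduction of the hindered ketone; the nucleophile should attack the carbonyl face opposite to C4 on the neighboring C3a and to the 8a-methyl group, so OH ends up cis to the angular methyl group and isopropyl cis to H-3a (C3 = R).

**Step 13**
Reactants: 21 (3R,3aS,4S,8aR)-6,8a-dimethyl-3-(propan-2-yl)-4-{[tri(propan-2-yl)silyl]oxy}-1,2,3,3a,4,5,8,8a-octahydroazulen-3-ol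
Product: 22 (3R,3aS,4S,8aR)-6,8a-dimethyl-3-(propan-2-yl)-1,2,3,3a,4,5,8,8a-octahydroazulene-3,4-diol
Conditions: Bu4NF, THF, 50 °C
Reagents that add atoms: none
Why: Fluoride-mediated cleavage of the TIPS ether gives the 3,4-diol without touching the tertiary alcohol or the alkene.

**Step 14**
Reactants: 22 (3R,3aS,4S,8aR)-6,8a-dimethyl-3-(propan-2-yl)-1,2,3,3a,4,5,8,8a-octahydroazulene-3,4-diol; 23 2,2-dimethyl-4H-1,3-benzodioxin-4-one (salicylic acid acetonide)
Product: 25 (3R,3aS,4S,8aR)-3-hydroxy-6,8a-dimethyl-3-(propan-2-yl)-1,2,3,3a,4,5,8,8a-octahydroazulen-4-yl 2-hydroxybenzoate, via sodium alkoxide 24 (not isolated)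
Conditions: NaN(SiMe3)2 (1.1 equiv), THF, 0 °C; then 23, 0 °C → rt
Reagents that add atoms: none
Why: Transesterification of a salicylic acid acetonide (benzodioxinone ring opening by an alkoxide with loss of acetone): the secondary C4 alkoxide attacks the activated lactone carbonyl while the hindered tertiary C3 hydroxyl stays inert, and the phenol is set free in the same step with retention at C4.

**Compound list**

1 | 2-bromo-3-methylcyclopent-2-en-1-one | CC1=C(Br)C(=O)CC1 | starting material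
2 | (1S)-2-bromo-3-methylcyclopent-2-en-1-ol | CC1=C(Br)[C@@H](O)CC1 | intermediate
3 | {[(1S)-2-bromo-3-methylcyclopent-2-en-1-yl]oxy}(tert-butyl)dimethylsilane | CC1=C(Br)[C@@H](O[Si](C)(C)C(C)(C)C)CC1 | intermediate
4 | [(5S)-5-{[tert-butyl(dimethyl)silyl]oxy}-2-methylcyclopent-1-en-1-yl]lithium | [Li]C1=C(C)CC[C@@H]1O[Si](C)(C)C(C)(C)C | intermediate
5 | 1-[(5S)-5-{[tert-butyl(dimethyl)silyl]oxy}-2-methylcyclopent-1-en-1-yl]ethan-1-one | CC(=O)C1=C(C)CC[C@@H]1O[Si](C)(C)C(C)(C)C | intermediate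
6 | methoxyallene (1-methoxypropa-1,2-diene) | COC=C=C | starting material
7 | (1-methoxypropa-1,2-dien-1-yl)lithium | [Li]C(OC)=C=C | intermediate
8 | tert-butyl(1-methoxypropa-1,2-dien-1-yl)dimethylsilane | COC(=C=C)[Si](C)(C)C(C)(C)C | intermediate
9 | 1-[tert-butyl(dimethyl)silyl]prop-2-en-1-one | C=CC(=O)[Si](C)(C)C(C)(C)C | intermediate
10 | lithium 1-[(5S)-5-{[tert-butyl(dimethyl)silyl]oxy}-2-methylcyclopent-1-en-1-yl]ethen-1-olate | [Li+].[O-]C(=C)C1=C(C)CC[C@@H]1O[Si](C)(C)C(C)(C)C | intermediate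
11 | lithium (1R,2S)-2-{[tert-butyl(dimethyl)silyl]oxy}-1-[(5S)-5-{[tert-butyl(dimethyl)silyl]oxy}-2-methylcyclopent-1-en-1-yl]-2-ethenylcyclopropan-1-olate (cyclopentenyl and ethenyl cis) | C=C[C@@]1(O[Si](C)(C)C(C)(C)C)C[C@@]1([O-])C1=C(C)CC[C@@H]1O[Si](C)(C)C(C)(C)C.[Li+] | intermediate
12 | lithium (3S,8aR)-3,6-bis{[tert-butyl(dimethyl)silyl]oxy}-8a-methyl-1,2,3,5,8,8a-hexahydroazulen-4-olate | CC(C)(C)[Si](C)(C)OC1=CC[C@@]2(C)CC[C@H](O[Si](C)(C)C(C)(C)C)C2=C([O-])C1.[Li+] | intermediate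
13 | (3S,3aR,8aR)-3,6-bis{[tert-butyl(dimethyl)silyl]oxy}-8a-methyl-2,3,3a,5,8,8a-hexahydroazulen-4(1H)-one | CC(C)(C)[Si](C)(C)OC1=CC[C@@]2(C)CC[C@H](O[Si](C)(C)C(C)(C)C)[C@@H]2C(=O)C1 | intermediate
14 | (3S,3aS,4S,8aR)-3,6-bis{[tert-butyl(dimethyl)silyl]oxy}-8a-methyl-1,2,3,3a,4,5,8,8a-octahydroazulen-4-ol | CC(C)(C)[Si](C)(C)OC1=CC[C@@]2(C)CC[C@H](O[Si](C)(C)C(C)(C)C)[C@@H]2[C@@H](O)C1 | intermediate
15 | (3S,3aR,4S,8aR)-3,6-bis{[tert-butyl(dimethyl)silyl]oxy}-8a-methyl-4-{[tri(propan-2-yl)silyl]oxy}-1,2,3,3a,4,5,8,8a-octahydroazulene | CC(C)(C)[Si](C)(C)OC1=CC[C@@]2(C)CC[C@H](O[Si](C)(C)C(C)(C)C)[C@@H]2[C@@H](O[Si](C(C)C)(C(C)C)C(C)C)C1 | intermediate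
16 | cesium (3S,3aR,4S,8aR)-3-{[tert-butyl(dimethyl)silyl]oxy}-8a-methyl-4-{[tri(propan-2-yl)silyl]oxy}-1,2,3,3a,4,5,8,8a-octahydroazulen-6-olate | [Cs+].[O-]C1=CC[C@@]2(C)CC[C@H](O[Si](C)(C)C(C)(C)C)[C@@H]2[C@@H](O[Si](C(C)C)(C(C)C)C(C)C)C1 | intermediate
17 | (3S,3aR,4S,8aR)-3-{[tert-butyl(dimethyl)silyl]oxy}-8a-methyl-4-{[tri(propan-2-yl)silyl]oxy}-1,2,3,3a,4,5,8,8a-octahydroazulen-6-yl trifluoromethanesulfonate | FC(F)(F)S(=O)(=O)OC1=CC[C@@]2(C)CC[C@H](O[Si](C)(C)C(C)(C)C)[C@@H]2[C@@H](O[Si](C(C)C)(C(C)C)C(C)C)C1 | intermediate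
18 | (3S,3aR,4S,8aR)-3-{[tert-butyl(dimethyl)silyl]oxy}-6,8a-dimethyl-4-{[tri(propan-2-yl)silyl]oxy}-1,2,3,3a,4,5,8,8a-octahydroazulene | CC1=CC[C@@]2(C)CC[C@H](O[Si](C)(C)C(C)(C)C)[C@@H]2[C@@H](O[Si](C(C)C)(C(C)C)C(C)C)C1 | intermediate
19 | (3S,3aR,4S,8aR)-6,8a-dimethyl-4-{[tri(propan-2-yl)silyl]oxy}-1,2,3,3a,4,5,8,8a-octahydroazulen-3-ol | CC1=CC[C@@]2(C)CC[C@H](O)[C@@H]2[C@@H](O[Si](C(C)C)(C(C)C)C(C)C)C1 | intermediate
20 | (3aS,4S,8aR)-6,8a-dimethyl-4-{[tri(propan-2-yl)silyl]oxy}-2,3a,4,5,8,8a-hexahydroazulen-3(1H)-one | CC1=CC[C@@]2(C)CCC(=O)[C@@H]2[C@@H](O[Si](C(C)C)(C(C)C)C(C)C)C1 | intermediate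
21 | (3R,3aS,4S,8aR)-6,8a-dimethyl-3-(propan-2-yl)-4-{[tri(propan-2-yl)silyl]oxy}-1,2,3,3a,4,5,8,8a-octahydroazulen-3-ol | CC1=CC[C@@]2(C)CC[C@@](O)(C(C)C)[C@@H]2[C@@H](O[Si](C(C)C)(C(C)C)C(C)C)C1 | intermediate
22 | (3R,3aS,4S,8aR)-6,8a-dimethyl-3-(propan-2-yl)-1,2,3,3a,4,5,8,8a-octahydroazulene-3,4-diol | CC1=CC[C@@]2(C)CC[C@@](O)(C(C)C)[C@@H]2[C@@H](O)C1 | intermediate
23 | 2,2-dimethyl-4H-1,3-benzodioxin-4-one | CC1(C)OC(=O)c2ccccc2O1 | starting material
24 | sodium (3R,3aS,4S,8aR)-3-hydroxy-6,8a-dimethyl-3-(propan-2-yl)-1,2,3,3a,4,5,8,8a-octahydroazulen-4-olate | CC1=CC[C@@]2(C)CC[C@@](O)(C(C)C)[C@@H]2[C@@H]([O-])C1.[Na+] | intermediate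
25 | (3R,3aS,4S,8aR)-3-hydroxy-6,8a-dimethyl-3-(propan-2-yl)-1,2,3,3a,4,5,8,8a-octahydroazulen-4-yl 2-hydroxybenzoate | CC1=CC[C@@]2(C)CC[C@@](O)(C(C)C)[C@@H]2[C@@H](OC(=O)c2ccccc2O)C1 | target

**Step count and risks**

Total step count: 14. Longest linear sequence: 13 steps (steps 1–3 and 5–14, from compound 1).

Steps most likely to fail:

1. Step 5 (key step). What may go wrong: conjugate addition of the enolate to the unsubstituted acryloylsilane (or its polymerization) may compete with carbonyl addition; the sigmatropic shift onto the methyl-bearing alkene carbon may be slow; facial control by the OTBS group may be incomplete. Fallback, from 5 back to 17: enolate 10 is made from 5 as before and combined with the β-silylated reagent (E)-1-[tert-butyl(dimethyl)silyl]-3-(trimethylsilyl)prop-2-en-1-one (C[Si](C)(C)/C=C/C(=O)[Si](C)(C)C(C)(C)C). Its β-silyl group blocks conjugate addition and stabilizes the carbanion, and this variant has the closest precedent; it should give the 8-trimethylsilyl ketone F1. Reduction with SmI2/H2O/Et3N and silylation with TIPSOTf/2,6-lutidine, as in steps 6 and 7, should give alcohol F2 and silyl ether F3. NBS (THF, −78 °C) converts the silyl enol ether into α-bromo ketone F4, and Bu4NF (THF, 0 °C) removes bromide together with the β-trimethylsilyl group (Fleming dehydrosilylation) to give enone F5. Conjugate reduction with LiBH(s-Bu)3 (THF, −78 °C) gives the regiodefined lithium enolate F6, which PhNTf2 traps as triflate 17.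

2. Step 6. What may go wrong: reduction from the open face may give the axial C4 carbinol, and the β,γ-unsaturated ketone may epimerize at C3a or lose its enol silyl group before it is reduced. Fallback, from 13 back to 14: LiBH(s-Bu)3 (THF, −78 °C) is expected to reduce 13 cleanly from the open face to the axial 4-epimeric alcohol F7. Mitsunobu inversion with chloroacetic acid (PPh3, DIAD, toluene, 0 °C) should give chloroacetate F8 with the C4 configuration of the target, and i-Bu2AlH (CH2Cl2, −78 °C) cleaves the ester to give 14.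

3. Step 12. What may go wrong: enolization or β-hydride reduction of the hindered ketone instead of addition, or attack from the wrong face. Fallback, from 20 back to 21: isopropenylmagnesium bromide with CeCl3 (THF, −78 °C), a smaller nucleophile without β-hydrogens on an sp3 carbon, should give isopropenyl carbinol F9. Hydrogenation with RhCl(PPh3)3 (H2, benzene, rt) reduces only the 1,1-disubstituted alkene and leaves the trisubstituted ring alkene, giving 21.

**Further compounds**

F1 | step 5 | 8-trimethylsilyl analogue of 13 (SiMe3 trans to the 8a-methyl group) | CC(C)(C)[Si](C)(C)OC1=C[C@@H]([Si](C)(C)C)[C@@]2(C)CC[C@H](O[Si](C)(C)C(C)(C)C)[C@@H]2C(=O)C1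
F2 | step 5 | 8-trimethylsilyl analogue of 14 | CC(C)(C)[Si](C)(C)OC1=C[C@@H]([Si](C)(C)C)[C@@]2(C)CC[C@H](O[Si](C)(C)C(C)(C)C)[C@@H]2[C@@H](O)C1
F3 | step 5 | 8-trimethylsilyl analogue of 15 | CC(C)(C)[Si](C)(C)OC1=C[C@@H]([Si](C)(C)C)[C@@]2(C)CC[C@H](O[Si](C)(C)C(C)(C)C)[C@@H]2[C@@H](O[Si](C(C)C)(C(C)C)C(C)C)C1
F4 | step 5 | 7-bromo-8-trimethylsilyl-6-ketone from F3 (3-OTBS, 4-OTIPS, bromide epimers at C7) | O=C1C(Br)[C@@H]([Si](C)(C)C)[C@@]2(C)CC[C@H](O[Si](C)(C)C(C)(C)C)[C@@H]2[C@@H](O[Si](C(C)C)(C(C)C)C(C)C)C1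
F5 | step 5 | 6-oxo-7,8-ene (cycloheptenone) with 3-OTBS, 4-OTIPS and 8a-methyl as in 17 | O=C1C=C[C@@]2(C)CC[C@H](O[Si](C)(C)C(C)(C)C)[C@@H]2[C@@H](O[Si](C(C)C)(C(C)C)C(C)C)C1
F6 | step 5 | lithium analogue of enolate 16 | [Li+].[O-]C1=CC[C@@]2(C)CC[C@H](O[Si](C)(C)C(C)(C)C)[C@@H]2[C@@H](O[Si](C(C)C)(C(C)C)C(C)C)C1
F7 | step 6 | (3S,3aS,4R,8aR)-4-epimer of 14 (axial 4-OH, cis to the 8a-methyl group) | CC(C)(C)[Si](C)(C)OC1=CC[C@@]2(C)CC[C@H](O[Si](C)(C)C(C)(C)C)[C@@H]2[C@H](O)C1
F8 | step 6 | chloroacetate of 14 | CC(C)(C)[Si](C)(C)OC1=CC[C@@]2(C)CC[C@H](O[Si](C)(C)C(C)(C)C)[C@@H]2[C@@H](OC(=O)CCl)C1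
F9 | step 12 | 3-(prop-1-en-2-yl) analogue of 21 | CC1=CC[C@@]2(C)CC[C@@](O)(C(C)=C)[C@@H]2[C@@H](O[Si](C(C)C)(C(C)C)C(C)C)C1
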